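## The problem

The target (29) is a flavonol whose ring A is fully substituted. It carries hydroxyls at C5 and C7, prenyl groups at C6 and C8, the ring oxygen at C8a and the carbonyl carbon C4 at C4a. Ring B is a 2,2-dimethyl-2H-chromene joined through its C7 to C2 of the pyranone (ring C), and C3 bears a hydroxyl. There is no stereocentre and no stereogenic double bond, so the task is purely one of regiochemistry and chemoselectivity. Ring A is a phloroglucinol: its three oxygens must be told apart, and its three carbons must receive two prenyl groups and one acyl group in a fixed pattern. The prenyl groups ortho to phenols and the chromene double bond do not tolerate strong Brønsted or Lewis acids, electrophilic halogen, peracids, dioxiranes or hydrogenation. This excludes a Friedel–Crafts or Fries acylation at C4a, benzyl ethers, and epoxidation routes to the C3 hydroxyl; the free flavonol is also sensitive to base and oxidants, so the phenols stay masked to the end. The enabling feature is that C8a (oxygen) and C4a (acyl carbon) are neighbours, flanked by C8 (prenyl) and C5 (oxygen). That is the pattern left by a 3-alkoxyaryne C4a≡C8a which takes up a carboxylate oxygen at the carbon remote from the alkoxy group and the acyl group at the carbon next to it.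

## Retrosynthesis

**Unmasking and the C3 oxygen (29 from 28 from 25).** The last cut is the two MOM ethers of 28. MOM is chosen because it directs the ring metalations needed earlier and is removed without hydrogenation or strong Lewis acid. The C3–O bond is cut next, back to flavone 25. A flavone can be deprotonated at C3 and the anion oxidized through boron. This avoids dioxirane epoxidation of the flavone and alkaline-peroxide chemistry on a chalcone, which the three electron-rich alkenes and the C5 oxygen (aurone formation) exclude. The cost is one step after ring closure.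

**Ring C (25 from 23).** Cutting O1–C2 leads to the o-hydroxyaryl ynone 23, which already holds every carbon of the target. The forward step only has to be a 6-endo closure rather than the 5-exo closure to an aurone; conjugate addition of a secondary amine followed by addition–elimination secures this.

**The key cut (23 from 14 and 21 through aryne 22).** O–C8a and C4a–C4 are cut together. This gives the o-silylaryl triflate 14 and the arylpropiolic acid 21, two halves of similar size. Acylation of a diprenylphloroglucinol at C4a would need Friedel–Crafts or Fries acid. Metalation–acylation of a tris-ether is feasible but leaves the three oxygens undifferentiated until a selective deprotection. The aryne insertion instead delivers the free C8a phenol next to the ketone, and forms both bonds at the most crowded edge of ring A, where strain release rather than steric access drives the reaction. The forward step must add the carboxylate regioselectively to aryne 22, transfer the acyl group before the aryl anion is protonated, and stop before ring C closes.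

**Aryne precursor (14 from 13 from 12).** The triflate comes from phenol 13, and 13 from diethylcarbamate 12. The carbamate is the group that singles out O1 and directs the metalations around it.

**Ring A substituents (12 from 9, 5, 3, 2, 1 and prenyl bromide 6).** The C–Si bond and the two C–prenyl bonds are cut by three directed ortho-metalations of carbamate 3, which is made from bis-MOM phenol 2 and phloroglucinol 1.
- A bulky silyl ether at O1 would shield exactly the two positions that must be metalated; a carbamate activates them.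
- Silicon is introduced first (3 to 5), at the C–H between the carbamate and a MOM ether. It then sits next to the future triflate oxygen whatever the order of the two prenylations (5 to 9 to 12).
- The three oxygens are differentiated once, at the first and cheapest step (1 to 2).

**Acid 21 (from 19, 18, 17, 15).** The carboxyl carbon is cut as CO2 from alkyne 19, and the alkyne as a Sonogashira partner of bromochromene 17. The pyran ring of 17 is cut to 4-bromo-2-hydroxybenzaldehyde 15 and an isobutenyl Grignard reagent. This fixes bromine at C7, whereas annulation of 3-bromophenol would give 5- and 7-bromo isomers.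

## Roads not taken

**Alternative 1:** Danheiser benzannulation of ring A.
- **Cut:** C8a–C8, C6–C7 and C4a–C8a.
- **Forward step:** heating 2-(3-methylbut-2-en-1-yl)-3-(triisopropylsilyloxy)cyclobut-2-en-1-one A1 with the silyl ynol ether triisopropyl[(5-methylhex-4-en-1-yn-1-yl)oxy]silane A2. The vinylketene from A1 adds [2+2] to A2, the cyclobutenone opens, and 6π closure gives 2,4-bis(3-methylbut-2-en-1-yl)-3,5-bis(triisopropylsilyloxy)phenol A3.
- **Merits:** both prenyl groups are in place, the future C8a oxygen is the only free phenol, and the three oxygens are differentiated by construction. This is better than the statistical first step of the chosen plan.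
- **Weak points:** A1 and A2 each need several steps from non-aromatic material, and the prenyl alkenes must survive prolonged heating beside ketenes. Most importantly, A3 still has hydrogen at C4a. The bond to the acyl carbon, the hardest bond of ring A, is postponed to exactly the acid-free acylation problem again.
- **Comparison:** the chosen plan starts from commercial phloroglucinol and makes the C4a and C8a bonds in one operation. Alternative 1 is longer overall and solves the easier half.

**Alternative 2:** thermal pyranone annulation on unprotected diprenylphloroglucinol.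
- **Cut:** C4a–C4 and O1–C2.
- **Forward step:** 2,4-bis(3-methylbut-2-en-1-yl)benzene-1,3,5-triol A4 and racemic ethyl 2-(benzoyloxy)-3-(2,2-dimethyl-2H-chromen-7-yl)-3-oxopropanoate A5 are heated without catalyst. The product is the 3-benzoate A6, 2-(2,2-dimethyl-2H-chromen-7-yl)-5,7-dihydroxy-6,8-bis(3-methylbut-2-en-1-yl)-4-oxo-4H-chromen-3-yl benzoate, one debenzoylation from 29.
- **Merits:** clearly the shortest road. It needs no protecting groups, the symmetry of A4 makes the regiochemistry automatic, and the C3 oxygen arrives with the ketoester. Steps 14 and 15 of the chosen plan have no counterpart.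
- **Weak points:** uncatalysed condensation of a phenol with a β-ketoester needs strong heating. Under that heating two prenyl groups ortho to free phenols can cyclize or migrate, and the chromene and the acyloxy ketoester are exposed as well. Direct C-prenylation of phloroglucinol to A4 is also unselective.
- **Comparison:** if A4 were at hand and survived the heating, this road would be better in step count. The chosen plan offers mild temperatures, masked phenols throughout the C–C bond formation, and a defined source of every substituent.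

**Alternative 3:** carbonylative three-component annulation.
- **Cut:** C4a–C4, C4–C3 and O1–C2.
- **Forward step:** 2-iodo-3,5-bis(methoxymethoxy)-4,6-bis(3-methylbut-2-en-1-yl)phenol A7, carbon monoxide and alkyne 19 combine under PdCl2(PPh3)2 and diethylamine. The product is 2-(2,2-dimethyl-2H-chromen-7-yl)-5,7-bis(methoxymethoxy)-6,8-bis(3-methylbut-2-en-1-yl)-4H-chromen-4-one A8, identical with flavone 25.
- **Merits:** three bonds form in one step and ring C closes with them. Alkyne 19 is used directly, so the carboxylation (step 11) and the separate ring closure (step 13) are saved. In convergence and step count this road is at least as good.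
- **Weak points:** A7 cannot be made by electrophilic iodination beside two prenyl groups, so it needs the same metalation sequence as 14. Zerovalent palladium must then insert into an electron-rich C–I bond flanked by two ortho oxygens, and CO insertion must outrun direct alkynylation (benzofuran) and 5-exo closure (aurone).
- **Comparison:** the chosen plan needs no metal insertion at the crowded carbon. The aryne reacts because of its strain, and its regiochemistry is set by the C5 oxygen.

Key step: step 12

Remark on the chemistry: the target has no stereocentre. Diol 16 forms as a racemate and loses its stereocentre in the same step. Enaminone 24 is drawn as the E isomer; either geometry closes to 25.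

## Route

Step 1
Reactants: 1 phloroglucinol (benzene-1,3,5-triol)
Product: 2 3,5-bis(methoxymethoxy)phenol
Conditions: MOMCl (2 equiv), iPr2NEt, DMF, 0 °C to rt
Reagents that add atoms: chloromethyl methyl ether, COCCl
Why: Base-mediated O-alkylation (acetal formation) with two equivalents of MOMCl is statistical, but it is done on the cheapest material and the bis-ether is separable from the mono- and tris-ethers; this is the only place where the three equivalent oxygens are told apart.

Step 2
Reactants: 2 3,5-bis(methoxymethoxy)phenol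
Product: 3 3,5-bis(methoxymethoxy)phenyl diethylcarbamate
Conditions: Et2NCOCl, K2CO3, MeCN, reflux
Reagents that add atoms: N,N-diethylcarbamoyl chloride, CCN(CC)C(Cl)=O
Why: O-Carbamoylation of the phenoxide; the diethylcarbamate is the strongest oxygen-based director for ortho-metalation and is orthogonal to the MOM acetals.

Step 3
Reactants: 3 3,5-bis(methoxymethoxy)phenyl diethylcarbamate
Product: 5 3,5-bis(methoxymethoxy)-2-(trimethylsilyl)phenyl diethylcarbamate, via aryllithium 4 (not isolated)
Conditions: sBuLi, TMEDA, THF, −78 °C; Me3SiCl, −78 °C to rt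
Reagents that add atoms: chlorotrimethylsilane, C[Si](C)(C)Cl
Why: Directed ortho-metalation; the C–H between the carbamate and a MOM ether is activated by both groups and by the stronger director, so it should be metalated before the site between the two MOM ethers, and silylation at −78 °C outruns the anionic ortho-Fries shift. With silicon introduced first it ends next to the future triflate oxygen regardless of the order of the later metalations.

Step 4
Reactants: 5 3,5-bis(methoxymethoxy)-2-(trimethylsilyl)phenyl diethylcarbamate; 6 1-bromo-3-methylbut-2-ene (prenyl bromide)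
Product: 9 3,5-bis(methoxymethoxy)-2-(3-methylbut-2-en-1-yl)-6-(trimethylsilyl)phenyl diethylcarbamate, via aryllithium 7 (not isolated), via arylcopper 8 (not isolated)
Conditions: sBuLi, TMEDA, THF, −78 °C; CuBr·SMe2, −78 °C; 6, −78 to 0 °C
Reagents that add atoms: none
Why: Second directed ortho-metalation at the remaining carbamate-flanked C–H, transmetalation to copper at −78 °C to forestall the anionic ortho-Fries rearrangement, and allylic substitution at the primary carbon of prenyl bromide. Should metalation instead take the site between the MOM ethers first, the isomer formed is carried to the same compound 12 by step 5.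

Step 5
Reactants: 9 3,5-bis(methoxymethoxy)-2-(3-methylbut-2-en-1-yl)-6-(trimethylsilyl)phenyl diethylcarbamate; 6 1-bromo-3-methylbut-2-ene (prenyl bromide)
Product: 12 3,5-bis(methoxymethoxy)-2,4-bis(3-methylbut-2-en-1-yl)-6-(trimethylsilyl)phenyl diethylcarbamate, via aryllithium 10 (not isolated), via arylcopper 11 (not isolated)
Conditions: sBuLi, TMEDA, THF, −78 °C; CuBr·SMe2, −78 °C; 6, −78 to 0 °C
Reagents that add atoms: none
Why: The last ring hydrogen lies between two MOM ethers, the classic doubly activated site for directed ortho-metalation, so kinetic ring metalation at −78 °C should outrun deprotonation of the benzylic–allylic CH2; copper-mediated prenylation as in step 4.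

Step 6
Reactants: 12 3,5-bis(methoxymethoxy)-2,4-bis(3-methylbut-2-en-1-yl)-6-(trimethylsilyl)phenyl diethylcarbamate
Product: 13 3,5-bis(methoxymethoxy)-2,4-bis(3-methylbut-2-en-1-yl)-6-(trimethylsilyl)phenol
Conditions: LiAlH4, THF, reflux; aq. KNaC4H4O6 (potassium sodium tartrate)
Reagents that add atoms: none
Why: Hydride reduction of the carbamate carbonyl releases the aryloxide and reduces the carbamoyl residue to a volatile amine; a non-hydrolytic cleavage is chosen because hot aqueous base would risk protodesilylation of the o-silylphenol, and the MOM ethers, alkenes and aryl–silicon bond are inert to LiAlH4.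

Step 7
Reactants: 13 3,5-bis(methoxymethoxy)-2,4-bis(3-methylbut-2-en-1-yl)-6-(trimethylsilyl)phenol
Product: 14 3,5-bis(methoxymethoxy)-2,4-bis(3-methylbut-2-en-1-yl)-6-(trimethylsilyl)phenyl trifluoromethanesulfonate
Conditions: Tf2O, pyridine, CH2Cl2, 0 °C
Reagents that add atoms: trifluoromethanesulfonic anhydride, O=S(=O)(OS(=O)(=O)C(F)(F)F)C(F)(F)F
Why: O-Sulfonylation of the hindered phenol gives the o-silylaryl triflate; pyridine keeps the medium non-acidic for the MOM acetals and the electron-rich aryl–silicon bond.

Step 8
Reactants: 15 4-bromo-2-hydroxybenzaldehyde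
Product: 17 7-bromo-2,2-dimethyl-2H-chromene, via diol 16 (not isolated)
Conditions: Me2C=CHMgBr (2.5 equiv), THF, 0 °C to rt; aq. NH4Cl; crude 16, PPTS (cat.), toluene, 80 °C
Reagents that add atoms: 2-methylprop-1-en-1-ylmagnesium bromide, CC(C)=C[Mg]Br
Why: Grignard 1,2-addition to the aldehyde (one equivalent is spent on the phenol) gives the racemic benzylic–allylic alcohol; mild acid ionizes it to the o-quinone methide, whose oxa-6π electrocyclization gives the 2H-chromene, so the stereocentre is lost and bromine is fixed at C7 by the starting aldehyde. An alkenyl Grignard reagent does not exchange with the aryl bromide.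

Step 9
Reactants: 17 7-bromo-2,2-dimethyl-2H-chromene
Product: 18 [(2,2-dimethyl-2H-chromen-7-yl)ethynyl]trimethylsilane
Conditions: Me3SiC≡CH, PdCl2(PPh3)2 (cat.), CuI (cat.), Et3N, 70 °C
Reagents that add atoms: ethynyltrimethylsilane, C#C[Si](C)(C)C
Why: Sonogashira coupling of the aryl bromide with the silyl-protected alkyne (zerovalent palladium formed in the flask, CuI as co-catalyst); the chromene double bond is not engaged under these conditions.

Step 10
Reactants: 18 [(2,2-dimethyl-2H-chromen-7-yl)ethynyl]trimethylsilane
Product: 19 7-ethynyl-2,2-dimethyl-2H-chromene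
Conditions: K2CO3 (cat.), MeOH, rt
Reagents that add atoms: none
Why: Methoxide-catalysed protodesilylation of the alkynyl C–Si bond.

Step 11
Reactants: 19 7-ethynyl-2,2-dimethyl-2H-chromene
Product: 21 3-(2,2-dimethyl-2H-chromen-7-yl)prop-2-ynoic acid, via lithium acetylide 20 (not isolated)
Conditions: nBuLi, THF, −78 °C; CO2; cold 1 M HCl
Reagents that add atoms: carbon dioxide, O=C=O
Why: Deprotonation of the terminal alkyne and carboxylation of the lithium acetylide; cold dilute acid frees the acid without touching the chromene.

Step 12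
Reactants: 14 3,5-bis(methoxymethoxy)-2,4-bis(3-methylbut-2-en-1-yl)-6-(trimethylsilyl)phenyl trifluoromethanesulfonate; 21 3-(2,2-dimethyl-2H-chromen-7-yl)prop-2-ynoic acid
Product: 23 3-(2,2-dimethyl-2H-chromen-7-yl)-1-[2-hydroxy-4,6-bis(methoxymethoxy)-3,5-bis(3-methylbut-2-en-1-yl)phenyl]prop-2-yn-1-one, via aryne 22 (not isolated)
Conditions: CsF (4 equiv), THF, 100 °C, sealed tube; aq. NH4Cl
Reagents that add atoms: none
Why: Fluoride attacks silicon of 14 and loss of triflate gives aryne 22 (C4a≡C8a), while excess CsF turns acid 21 into its cesium carboxylate. The carboxylate oxygen adds to C8a, the aryne carbon remote from the C5 methoxymethoxy group: the inductively withdrawing oxygen substituent makes that carbon the more electrophilic one and places the developing carbanion at C4a, next to the C–O bond; the primary alkyl (prenyl) group at C8 opposes this only weakly. The aryl anion at C4a then attacks the adjacent ester carbonyl through a four-membered alkoxide, which opens to the o-acyl phenoxide, so that O–C8a and C4a–C4 are formed by net insertion into the C–O bond of the acid. The closest known reaction is the fluoride-induced insertion of arynes into carboxylic acids to give o-hydroxyaryl ketones, arylpropiolic acids included; the tetrasubstituted aryne is the extension. No ring is closed and no stereocentre is formed. Acyl transfer must beat protonation of the aryl anion, which the aprotic medium, the fully deprotonated acid and the elevated temperature favour; the anionic carboxylate, present throughout, should outcompete ene or cycloaddition reactions of the aryne with the prenyl, chromene and alkyne π bonds. The temperature is kept at the lowest value that still gives acyl transfer and the reaction is stopped when 14 is consumed, so that the chelated phenoxide of 23 does not close ring C under fluoride; any 6-endo product formed early is compound 25 of the next step.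

Step 13
Reactants: 23 3-(2,2-dimethyl-2H-chromen-7-yl)-1-[2-hydroxy-4,6-bis(methoxymethoxy)-3,5-bis(3-methylbut-2-en-1-yl)phenyl]prop-2-yn-1-one
Product: 25 2-(2,2-dimethyl-2H-chromen-7-yl)-5,7-bis(methoxymethoxy)-6,8-bis(3-methylbut-2-en-1-yl)-4H-chromen-4-one, via enaminone 24 (not isolated)
Conditions: Et2NH, EtOH, 60 °C
Reagents that add atoms: none
Why: Conjugate addition of diethylamine to the ynone gives the enaminone, and the ortho phenol displaces the amine by addition–elimination at the β-carbon (net 6-endo closure of ring C); the amine pathway avoids the 5-exo closure to an aurone that alkoxide bases can give.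

Step 14
Reactants: 25 2-(2,2-dimethyl-2H-chromen-7-yl)-5,7-bis(methoxymethoxy)-6,8-bis(3-methylbut-2-en-1-yl)-4H-chromen-4-one
Product: 28 2-(2,2-dimethyl-2H-chromen-7-yl)-3-hydroxy-5,7-bis(methoxymethoxy)-6,8-bis(3-methylbut-2-en-1-yl)-4H-chromen-4-one, via 3-lithioflavone 26 (not isolated), via boronate 27 (not isolated)
Conditions: LiN(iPr)2, THF, −78 °C; B(OMe)3, −78 to 0 °C; H2O2 (30%), AcOH, 0 °C
Reagents that add atoms: hydrogen peroxide, OO
Why: Deprotonation of the flavone at C3 (α-position of the vinylogous ester), trapping as the boronate and C–B oxidation is a known way from flavones to flavonols; C3–H is far more acidic than the benzylic–allylic CH2 groups, and H2O2 in acetic acid at 0 °C without mineral acid forms little peracid, so the three alkenes are spared.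

Step 15
Reactants: 28 2-(2,2-dimethyl-2H-chromen-7-yl)-3-hydroxy-5,7-bis(methoxymethoxy)-6,8-bis(3-methylbut-2-en-1-yl)-4H-chromen-4-one
Product: 29 2-(2,2-dimethyl-2H-chromen-7-yl)-3,5,7-trihydroxy-6,8-bis(3-methylbut-2-en-1-yl)-4H-chromen-4-one
Conditions: HCl (1 M, MeOH–H2O), 45 °C
Reagents that add atoms: none
Why: Acid-catalysed transacetalization to methanol removes both MOM groups (the chelated C5 ether first); dilute acid at moderate temperature is the usual end of prenylated flavonoid syntheses and is kept short to avoid cyclization of the prenyl groups onto the freed phenols.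

## Compound list

1 | phloroglucinol (benzene-1,3,5-triol) | Oc1cc(O)cc(O)c1 | starting material
2 | 3,5-bis(methoxymethoxy)phenol | COCOc1cc(O)cc(OCOC)c1 | intermediate
3 | 3,5-bis(methoxymethoxy)phenyl diethylcarbamate | CCN(CC)C(=O)Oc1cc(OCOC)cc(OCOC)c1 | intermediate
4 | [2-(diethylcarbamoyloxy)-4,6-bis(methoxymethoxy)phenyl]lithium | CCN(CC)C(=O)Oc1cc(OCOC)cc(OCOC)c1[Li] | intermediate
5 | 3,5-bis(methoxymethoxy)-2-(trimethylsilyl)phenyl diethylcarbamate | CCN(CC)C(=O)Oc1cc(OCOC)cc(OCOC)c1[Si](C)(C)C | intermediate
6 | 1-bromo-3-methylbut-2-ene (prenyl bromide) | CC(C)=CCBr | starting material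
7 | [2-(diethylcarbamoyloxy)-4,6-bis(methoxymethoxy)-3-(trimethylsilyl)phenyl]lithium | CCN(CC)C(=O)Oc1c([Li])c(OCOC)cc(OCOC)c1[Si](C)(C)C | intermediate
8 | [2-(diethylcarbamoyloxy)-4,6-bis(methoxymethoxy)-3-(trimethylsilyl)phenyl]copper | CCN(CC)C(=O)Oc1c([Cu])c(OCOC)cc(OCOC)c1[Si](C)(C)C | intermediate
9 | 3,5-bis(methoxymethoxy)-2-(3-methylbut-2-en-1-yl)-6-(trimethylsilyl)phenyl diethylcarbamate | CCN(CC)C(=O)Oc1c(CC=C(C)C)c(OCOC)cc(OCOC)c1[Si](C)(C)C | intermediate
10 | [4-(diethylcarbamoyloxy)-2,6-bis(methoxymethoxy)-3-(3-methylbut-2-en-1-yl)-5-(trimethylsilyl)phenyl]lithium | CCN(CC)C(=O)Oc1c(CC=C(C)C)c(OCOC)c([Li])c(OCOC)c1[Si](C)(C)C | intermediate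
11 | [4-(diethylcarbamoyloxy)-2,6-bis(methoxymethoxy)-3-(3-methylbut-2-en-1-yl)-5-(trimethylsilyl)phenyl]copper | CCN(CC)C(=O)Oc1c(CC=C(C)C)c(OCOC)c([Cu])c(OCOC)c1[Si](C)(C)C | intermediate
12 | 3,5-bis(methoxymethoxy)-2,4-bis(3-methylbut-2-en-1-yl)-6-(trimethylsilyl)phenyl diethylcarbamate | CCN(CC)C(=O)Oc1c(CC=C(C)C)c(OCOC)c(CC=C(C)C)c(OCOC)c1[Si](C)(C)C | intermediate
13 | 3,5-bis(methoxymethoxy)-2,4-bis(3-methylbut-2-en-1-yl)-6-(trimethylsilyl)phenol | COCOc1c(CC=C(C)C)c(OCOC)c([Si](C)(C)C)c(O)c1CC=C(C)C | intermediate
14 | 3,5-bis(methoxymethoxy)-2,4-bis(3-methylbut-2-en-1-yl)-6-(trimethylsilyl)phenyl trifluoromethanesulfonate | COCOc1c(CC=C(C)C)c(OCOC)c([Si](C)(C)C)c(OS(=O)(=O)C(F)(F)F)c1CC=C(C)C | intermediate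
15 | 4-bromo-2-hydroxybenzaldehyde | O=Cc1ccc(Br)cc1O | starting material
16 | 5-bromo-2-(1-hydroxy-3-methylbut-2-en-1-yl)phenol (racemic) | CC(C)=CC(O)c1ccc(Br)cc1O | intermediate
17 | 7-bromo-2,2-dimethyl-2H-chromene | CC1(C)C=Cc2ccc(Br)cc2O1 | intermediate
18 | [(2,2-dimethyl-2H-chromen-7-yl)ethynyl]trimethylsilane | CC1(C)C=Cc2ccc(C#C[Si](C)(C)C)cc2O1 | intermediate
19 | 7-ethynyl-2,2-dimethyl-2H-chromene | CC1(C)C=Cc2ccc(C#C)cc2O1 | intermediate
20 | [(2,2-dimethyl-2H-chromen-7-yl)ethynyl]lithium | CC1(C)C=Cc2ccc(C#C[Li])cc2O1 | intermediate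
21 | 3-(2,2-dimethyl-2H-chromen-7-yl)prop-2-ynoic acid | CC1(C)C=Cc2ccc(C#CC(=O)O)cc2O1 | intermediate
22 | 1,2-didehydro-3,5-bis(methoxymethoxy)-4,6-bis(3-methylbut-2-en-1-yl)benzene (aryne) | COCOC1=C(CC=C(C)C)C(OCOC)=C(CC=C(C)C)C#C1 | intermediate
23 | 3-(2,2-dimethyl-2H-chromen-7-yl)-1-[2-hydroxy-4,6-bis(methoxymethoxy)-3,5-bis(3-methylbut-2-en-1-yl)phenyl]prop-2-yn-1-one | COCOc1c(CC=C(C)C)c(OCOC)c(C(=O)C#Cc2ccc3c(c2)OC(C)(C)C=C3)c(O)c1CC=C(C)C | intermediate
24 | (2E)-3-(diethylamino)-3-(2,2-dimethyl-2H-chromen-7-yl)-1-[2-hydroxy-4,6-bis(methoxymethoxy)-3,5-bis(3-methylbut-2-en-1-yl)phenyl]prop-2-en-1-one | CCN(CC)/C(=C/C(=O)c1c(O)c(CC=C(C)C)c(OCOC)c(CC=C(C)C)c1OCOC)c1ccc2c(c1)OC(C)(C)C=C2 | intermediate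
25 | 2-(2,2-dimethyl-2H-chromen-7-yl)-5,7-bis(methoxymethoxy)-6,8-bis(3-methylbut-2-en-1-yl)-4H-chromen-4-one | COCOc1c(CC=C(C)C)c(OCOC)c2c(=O)cc(-c3ccc4c(c3)OC(C)(C)C=C4)oc2c1CC=C(C)C | intermediate
26 | [2-(2,2-dimethyl-2H-chromen-7-yl)-5,7-bis(methoxymethoxy)-6,8-bis(3-methylbut-2-en-1-yl)-4-oxo-4H-chromen-3-yl]lithium | COCOc1c(CC=C(C)C)c(OCOC)c2c(=O)c([Li])c(-c3ccc4c(c3)OC(C)(C)C=C4)oc2c1CC=C(C)C | intermediate
27 | dimethyl [2-(2,2-dimethyl-2H-chromen-7-yl)-5,7-bis(methoxymethoxy)-6,8-bis(3-methylbut-2-en-1-yl)-4-oxo-4H-chromen-3-yl]boronate | COCOc1c(CC=C(C)C)c(OCOC)c2c(=O)c(B(OC)OC)c(-c3ccc4c(c3)OC(C)(C)C=C4)oc2c1CC=C(C)C | intermediate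
28 | 2-(2,2-dimethyl-2H-chromen-7-yl)-3-hydroxy-5,7-bis(methoxymethoxy)-6,8-bis(3-methylbut-2-en-1-yl)-4H-chromen-4-one | COCOc1c(CC=C(C)C)c(OCOC)c2c(=O)c(O)c(-c3ccc4c(c3)OC(C)(C)C=C4)oc2c1CC=C(C)C | intermediate
29 | 2-(2,2-dimethyl-2H-chromen-7-yl)-3,5,7-trihydroxy-6,8-bis(3-methylbut-2-en-1-yl)-4H-chromen-4-one | CC(C)=CCc1c(O)c(CC=C(C)C)c2oc(-c3ccc4c(c3)OC(C)(C)C=C4)c(O)c(=O)c2c1O | target

## Step count and risks

Total: 15 steps. Longest linear sequence: 11 steps (steps 1–7, then 12–15). The ring B branch (steps 8–11) joins at step 12.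

**Step 12 (key step).**
- **What may go wrong:** the aryl anion at C4a may be protonated before it attacks the ester carbonyl, giving O-arylation without the C–C bond. The alkynoate may lose CO2 at the temperature that acyl transfer needs. The phenoxide of the product may close ring C unselectively under fluoride. Addition at the wrong aryne carbon is the less likely failure.
- **Fallback without an aryne:** it sets out from 1 and 21 and returns at 23.
  - Exhaustive protection of 1 (NaH, MOMCl, DMF) gives 1,3,5-tris(methoxymethoxy)benzene F1.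
  - Two rounds of lithiation between MOM ethers (nBuLi, THF, 0 °C) and copper-mediated prenylation with 6 give 1,3,5-tris(methoxymethoxy)-2-(3-methylbut-2-en-1-yl)benzene F2, then 1,3,5-tris(methoxymethoxy)-2,4-bis(3-methylbut-2-en-1-yl)benzene F3.
  - Acid 21 is converted with MeNHOMe·HCl and a carbodiimide into 3-(2,2-dimethyl-2H-chromen-7-yl)-N-methoxy-N-methylprop-2-ynamide F4.
  - Lithiation of F3 at its last ring position and acylation with F4 give 3-(2,2-dimethyl-2H-chromen-7-yl)-1-[2,4,6-tris(methoxymethoxy)-3,5-bis(3-methylbut-2-en-1-yl)phenyl]prop-2-yn-1-one F5.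
  - Chelation-controlled removal of one of the two equivalent ortho MOM groups with MgBr2·OEt2 returns to 23.

**Step 5.**
- **What may go wrong:** lateral metalation. The benzylic–allylic CH2 of the prenyl group next to the carbamate may be deprotonated, followed by a 1,4-carbamoyl shift, in competition with ring metalation between the MOM ethers.
- **Fallback:** the prenyl group between the MOM ethers is installed before the carbamate exists. It sets out from 2 and returns at 12.
  - iPr3SiCl and imidazole give [3,5-bis(methoxymethoxy)phenoxy]triisopropylsilane F6. Its bulky silyl ether shields both ortho positions, so nBuLi metalates only between the MOM ethers.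
  - Prenylation with 6 gives [3,5-bis(methoxymethoxy)-4-(3-methylbut-2-en-1-yl)phenoxy]triisopropylsilane F7.
  - Bu4NF gives 3,5-bis(methoxymethoxy)-4-(3-methylbut-2-en-1-yl)phenol F8.
  - Et2NCOCl gives 3,5-bis(methoxymethoxy)-4-(3-methylbut-2-en-1-yl)phenyl diethylcarbamate F9.
  - sBuLi/TMEDA then Me3SiCl gives 3,5-bis(methoxymethoxy)-4-(3-methylbut-2-en-1-yl)-2-(trimethylsilyl)phenyl diethylcarbamate F10.
  - A last metalation at the only ring hydrogen left, now between the carbamate and a MOM ether, and prenylation with 6 give 12. In this order the only benzylic CH2 present is flanked by MOM ethers alone.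

**Step 6.**
- **What may go wrong:** hydride attack at the carbonyl of the di-ortho-substituted carbamate may be sluggish. The silyl group may be lost from the o-silylphenoxide under forcing conditions or on work-up.
- **Fallback:** a carbamate that leaves by elimination instead of attack at the carbonyl. It sets out from 2 and returns at 14.
  - Isopropyl isocyanate (cat. Et3N) gives 3,5-bis(methoxymethoxy)phenyl isopropylcarbamate F11.
  - The three metalations are run after N-silylation in the flask (Me3SiOTf, TMEDA; then nBuLi, −78 °C) with the same electrophiles. They give in turn 3,5-bis(methoxymethoxy)-2-(trimethylsilyl)phenyl isopropylcarbamate F12, 3,5-bis(methoxymethoxy)-2-(3-methylbut-2-en-1-yl)-6-(trimethylsilyl)phenyl isopropylcarbamate F13 and 3,5-bis(methoxymethoxy)-2,4-bis(3-methylbut-2-en-1-yl)-6-(trimethylsilyl)phenyl isopropylcarbamate F14.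
  - Et2NH and DBU in MeCN at 40 °C deprotonate the N–H and expel the aryloxide with loss of isopropyl isocyanate. PhNTf2 added to the same flask triflates the phenoxide to give 14.

**Step 15.**
- **What may go wrong:** acid may cyclize a prenyl group onto the neighbouring freed phenol (chroman formation) or add solvent to the chromene double bond before the hindered C7 MOM ether is cleaved.
- **Fallback:** non-protic cleavage by silyl transfer. It sets out from 28 and returns at 29.
  - Me3SiOTf and 2,2′-bipyridyl in MeCN at 0 °C exchange the aryl MOM ethers for silyl ethers (and silylate the C3 hydroxyl), giving 2-(2,2-dimethyl-2H-chromen-7-yl)-6,8-bis(3-methylbut-2-en-1-yl)-3,5,7-tris(trimethylsilyloxy)-4H-chromen-4-one F15.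
  - Water at neutral pH hydrolyses F15 to 29.

## Further compounds

F1 | step 12 | 1,3,5-tris(methoxymethoxy)benzene | COCOc1cc(OCOC)cc(OCOC)c1
F2 | step 12 | 1,3,5-tris(methoxymethoxy)-2-(3-methylbut-2-en-1-yl)benzene | COCOc1cc(OCOC)c(CC=C(C)C)c(OCOC)c1
F3 | step 12 | 1,3,5-tris(methoxymethoxy)-2,4-bis(3-methylbut-2-en-1-yl)benzene | COCOc1cc(OCOC)c(CC=C(C)C)c(OCOC)c1CC=C(C)C
F4 | step 12 | 3-(2,2-dimethyl-2H-chromen-7-yl)-N-methoxy-N-methylprop-2-ynamide | CON(C)C(=O)C#Cc1ccc2c(c1)OC(C)(C)C=C2
F5 | step 12 | 3-(2,2-dimethyl-2H-chromen-7-yl)-1-[2,4,6-tris(methoxymethoxy)-3,5-bis(3-methylbut-2-en-1-yl)phenyl]prop-2-yn-1-one | COCOc1c(CC=C(C)C)c(OCOC)c(C(=O)C#Cc2ccc3c(c2)OC(C)(C)C=C3)c(OCOC)c1CC=C(C)C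
F6 | step 5 | [3,5-bis(methoxymethoxy)phenoxy]triisopropylsilane | COCOc1cc(OCOC)cc(O[Si](C(C)C)(C(C)C)C(C)C)c1
F7 | step 5 | [3,5-bis(methoxymethoxy)-4-(3-methylbut-2-en-1-yl)phenoxy]triisopropylsilane | COCOc1cc(O[Si](C(C)C)(C(C)C)C(C)C)cc(OCOC)c1CC=C(C)C
F8 | step 5 | 3,5-bis(methoxymethoxy)-4-(3-methylbut-2-en-1-yl)phenol | COCOc1cc(O)cc(OCOC)c1CC=C(C)C
F9 | step 5 | 3,5-bis(methoxymethoxy)-4-(3-methylbut-2-en-1-yl)phenyl diethylcarbamate | CCN(CC)C(=O)Oc1cc(OCOC)c(CC=C(C)C)c(OCOC)c1
F10 | step 5 | 3,5-bis(methoxymethoxy)-4-(3-methylbut-2-en-1-yl)-2-(trimethylsilyl)phenyl diethylcarbamate | CCN(CC)C(=O)Oc1cc(OCOC)c(CC=C(C)C)c(OCOC)c1[Si](C)(C)C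
F11 | step 6 | 3,5-bis(methoxymethoxy)phenyl isopropylcarbamate | CC(C)NC(=O)Oc1cc(OCOC)cc(OCOC)c1
F12 | step 6 | 3,5-bis(methoxymethoxy)-2-(trimethylsilyl)phenyl isopropylcarbamate | CC(C)NC(=O)Oc1cc(OCOC)cc(OCOC)c1[Si](C)(C)C
F13 | step 6 | 3,5-bis(methoxymethoxy)-2-(3-methylbut-2-en-1-yl)-6-(trimethylsilyl)phenyl isopropylcarbamate | CC(C)NC(=O)Oc1c(CC=C(C)C)c(OCOC)cc(OCOC)c1[Si](C)(C)C
F14 | step 6 | 3,5-bis(methoxymethoxy)-2,4-bis(3-methylbut-2-en-1-yl)-6-(trimethylsilyl)phenyl isopropylcarbamate | CC(C)NC(=O)Oc1c(CC=C(C)C)c(OCOC)c(CC=C(C)C)c(OCOC)c1[Si](C)(C)C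
F15 | step 15 | 2-(2,2-dimethyl-2H-chromen-7-yl)-6,8-bis(3-methylbut-2-en-1-yl)-3,5,7-tris(trimethylsilyloxy)-4H-chromen-4-one | CC(C)=CCc1c(O[Si](C)(C)C)c(CC=C(C)C)c2oc(-c3ccc4c(c3)OC(C)(C)C=C4)c(O[Si](C)(C)C)c(=O)c2c1O[Si](C)(C)C
A1 | alternative 1 | 2-(3-methylbut-2-en-1-yl)-3-(triisopropylsilyloxy)cyclobut-2-en-1-one | CC(C)=CCC1=C(O[Si](C(C)C)(C(C)C)C(C)C)CC1=O
A2 | alternative 1 | triisopropyl[(5-methylhex-4-en-1-yn-1-yl)oxy]silane | CC(C)=CCC#CO[Si](C(C)C)(C(C)C)C(C)C
A3 | alternative 1 | 2,4-bis(3-methylbut-2-en-1-yl)-3,5-bis(triisopropylsilyloxy)phenol | CC(C)=CCc1c(O)cc(O[Si](C(C)C)(C(C)C)C(C)C)c(CC=C(C)C)c1O[Si](C(C)C)(C(C)C)C(C)C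
A4 | alternative 2 | 2,4-bis(3-methylbut-2-en-1-yl)benzene-1,3,5-triol | CC(C)=CCc1c(O)cc(O)c(CC=C(C)C)c1O
A5 | alternative 2 | ethyl 2-(benzoyloxy)-3-(2,2-dimethyl-2H-chromen-7-yl)-3-oxopropanoate (racemic) | CCOC(=O)C(OC(=O)c1ccccc1)C(=O)c1ccc2c(c1)OC(C)(C)C=C2
A6 | alternative 2 | 2-(2,2-dimethyl-2H-chromen-7-yl)-5,7-dihydroxy-6,8-bis(3-methylbut-2-en-1-yl)-4-oxo-4H-chromen-3-yl benzoate | CC(C)=CCc1c(O)c(CC=C(C)C)c2oc(-c3ccc4c(c3)OC(C)(C)C=C4)c(OC(=O)c3ccccc3)c(=O)c2c1O
A7 | alternative 3 | 2-iodo-3,5-bis(methoxymethoxy)-4,6-bis(3-methylbut-2-en-1-yl)phenol | COCOc1c(I)c(O)c(CC=C(C)C)c(OCOC)c1CC=C(C)C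
A8 | alternative 3 | 2-(2,2-dimethyl-2H-chromen-7-yl)-5,7-bis(methoxymethoxy)-6,8-bis(3-methylbut-2-en-1-yl)-4H-chromen-4-one | COCOc1c(CC=C(C)C)c(OCOC)c2c(=O)cc(-c3ccc4c(c3)OC(C)(C)C=C4)oc2c1CC=C(C)C
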